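**Plan**
1. Numbering: naphthalene C1 (ring C, 3,4-dimethoxyphenyl), C2 (OH), C3 (CHO), C4 (H), C7 (OH), C8 (OMe); ring A is the C5–C8 benzo ring, ring B the C1–C4 ring.
2. Cuts, in order: C3–CHO (MOM-directed lithiation, DMF), C2–O (from C2–Br), then C1–C2 and C2–C3 together. C2 is a single heteroatom-bearing carbon between aryl-bearing C1 and C3, so ring B is the five-membered ring of a 3-arylindene with one dibromocarbene carbon inserted into its C=C bond.
3. Further cuts: C1–ring C (aryl Grignard plus indanone) and the aryl–C(=O) bond of the indanone (bromine-blocked Friedel–Crafts closure from dihydroferulic acid).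
4. Forward order: ring A (given) → five-membered ring (step 3) → ring C attached (step 5) → ring B by one-carbon expansion (step 6) → oxygen at C2 (step 7) → formyl at C3 (steps 8, 9) → deprotection (step 10).
5. Stereochemistry: the target has no stereocentre; intermediates 10, 13 and 20 are racemic and lose their stereocentres in the same flask.

Key step: step 6

Assumption: rotation about the C1–ring C bond is taken as free (target achiral), and the C7 phenol is carried as an isopropyl ether because it withstands hydrogenolysis, tert-butoxide and alkyllithiums and is cleaved by BCl3 without loss of methyl ethers.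

**Step 1**
Reactants: 1 3-(4-hydroxy-3-methoxyphenyl)propanoic acid
Product: 3 3-[3-methoxy-4-(propan-2-yloxy)phenyl]propanoic acid, via isopropyl ester 2 (not isolated)
Conditions: 2-bromopropane (3 equiv), K2CO3, DMF, 70 °C; then 2 M NaOH, MeOH, 60 °C; HCl to pH 2
Reagents that add atoms: 2-bromopropane, CC(C)Br
Why: Williamson etherification of the phenoxide in DMF followed by saponification of whatever isopropyl ester has formed should funnel all material to the ether acid.

**Step 2**
Reactants: 3 3-[3-methoxy-4-(propan-2-yloxy)phenyl]propanoic acid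
Product: 4 3-[2-bromo-5-methoxy-4-(propan-2-yloxy)phenyl]propanoic acid
Conditions: NBS (1.05 equiv), MeCN, 0 °C → rt, dark
Reagents that add atoms: N-bromosuccinimide, O=C1CCC(=O)N1Br
Why: Electrophilic aromatic bromination should go para to the methoxy group (ortho to the side chain), as is usual for 4-alkyl-1,2-dialkoxybenzenes, and so blocks the site where the acylium ion would otherwise attack.

**Step 3**
Reactants: 4 3-[2-bromo-5-methoxy-4-(propan-2-yloxy)phenyl]propanoic acid
Product: 6 4-bromo-7-methoxy-6-(propan-2-yloxy)-2,3-dihydro-1H-inden-1-one, via acid chloride 5 (not isolated)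
Conditions: (COCl)2, DMF (cat.), CH2Cl2, 0 °C → rt; evaporate; SnCl4 (1.2 equiv), CH2Cl2, −20 → 0 °C
Reagents that add atoms: none
Why: Intramolecular Friedel–Crafts acylation can only close the five-membered ring at the remaining ortho carbon between side chain and methoxy group, and SnCl4 at low temperature should spare the isopropyl ether and the methoxy group next to the new carbonyl.

**Step 4**
Reactants: 6 4-bromo-7-methoxy-6-(propan-2-yloxy)-2,3-dihydro-1H-inden-1-one
Product: 7 7-methoxy-6-(propan-2-yloxy)-2,3-dihydro-1H-inden-1-one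
Conditions: H2 (1 atm), 10% Pd/C, Et3N, EtOAc, rt
Reagents that add atoms: none
Why: Catalytic hydrodehalogenation of the aryl C–Br bond with Et3N as HBr scavenger is fast at 1 atm, while the aryl ketone and the alkyl aryl ethers should not be reduced under these basic, low-pressure conditions.

**Step 5**
Reactants: 7 7-methoxy-6-(propan-2-yloxy)-2,3-dihydro-1H-inden-1-one; 8 4-bromo-1,2-dimethoxybenzene
Product: 11 3-(3,4-dimethoxyphenyl)-4-methoxy-5-(propan-2-yloxy)-1H-indene, via Grignard reagent 9 (not isolated), via tertiary carbinol 10 (not isolated)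
Conditions: 8, Mg, I2 (cat.), THF, reflux; then 7, THF, 0 °C → rt; then 2 M HCl, rt
Reagents that add atoms: none
Why: Grignard 1,2-addition to the indanone carbonyl and acid-induced E1 dehydration of the doubly benzylic tertiary carbinol on work-up should give the conjugated 3-aryl-1H-indene, the only alkene that elimination toward C2 can form.

**Step 6**
Reactants: 11 3-(3,4-dimethoxyphenyl)-4-methoxy-5-(propan-2-yloxy)-1H-indene; 12 bromoform
Product: 14 2-bromo-1-(3,4-dimethoxyphenyl)-8-methoxy-7-(propan-2-yloxy)naphthalene, via dibromocyclopropane 13 (not isolated)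
Conditions: CHBr3 (2 equiv), KOtBu (3 equiv, added in portions), toluene, −20 °C → rt
Reagents that add atoms: none
Why: Deprotonation of bromoform (far more acidic than the indene CH2) and loss of bromide gives singlet dibromocarbene, which adds in a concerted [2+1] cheletropic fashion to the only alkene of 11, the electron-rich styrenic C2=C3 bond, closing the three-membered ring of 13. Ionisation of one bromide with concerted disrotatory two-electron electrocyclic opening of the ring-fusion bond (cyclopropyl-to-allyl cation rearrangement) turns the five-membered ring into six-membered ring B, the cation being stabilised at C1 by ring A and ring C. Loss of the C4 proton to tert-butoxide aromatises ring B and leaves bromine on the inserted carbon C2, between aryl-bearing C1 and C3–H. The closest known reaction type is the dihalocarbene ring expansion of indenes to 2-halonaphthalenes, the carbocyclic counterpart of the Ciamician–Dennstedt rearrangement. No stereocentre survives, since 13 is racemic, cis-fused by necessity and consumed in the flask. The step needs chemoselectivity for the alkene over the alkoxy-arenes, which aryl ethers (unlike phenoxides) allow, and regiocontrol, which follows because the conjugated isomer 11 is the favoured indene tautomer and the carbene carbon can then only end between C1 and C3.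

**Step 7**
Reactants: 14 2-bromo-1-(3,4-dimethoxyphenyl)-8-methoxy-7-(propan-2-yloxy)naphthalene
Product: 17 1-(3,4-dimethoxyphenyl)-8-methoxy-7-(propan-2-yloxy)naphthalen-2-ol, via aryllithium 15 (not isolated), via lithium borate 16 (not isolated)
Conditions: n-BuLi, THF, −78 °C; B(OMe)3, −78 °C → rt; AcOH, 30% H2O2, 0 °C → rt
Reagents that add atoms: hydrogen peroxide, OO
Why: Bromine–lithium exchange is much faster than any ortho-deprotonation at −78 °C, the aryllithium is trapped as the borate, and peroxide-induced 1,2-migration of the aryl group from boron to oxygen (boronate oxidation) should place the hydroxyl exactly at C2.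

**Step 8**
Reactants: 17 1-(3,4-dimethoxyphenyl)-8-methoxy-7-(propan-2-yloxy)naphthalen-2-ol
Product: 18 1-(3,4-dimethoxyphenyl)-8-methoxy-2-(methoxymethoxy)-7-(propan-2-yloxy)naphthalene
Conditions: NaH, MOMCl, THF, 0 °C → rt
Reagents that add atoms: chloromethyl methyl ether, COCCl
Why: Williamson-type O-alkylation of the sodium naphthoxide masks the phenol as a strong directing group for lithiation that is later cleaved together with the isopropyl ether.

**Step 9**
Reactants: 18 1-(3,4-dimethoxyphenyl)-8-methoxy-2-(methoxymethoxy)-7-(propan-2-yloxy)naphthalene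
Product: 21 4-(3,4-dimethoxyphenyl)-5-methoxy-3-(methoxymethoxy)-6-(propan-2-yloxy)naphthalene-2-carbaldehyde, via C3-lithio species 19 (not isolated), via lithium hemiaminal alkoxide 20 (not isolated)
Conditions: n-BuLi, TMEDA, THF, −78 → 0 °C; DMF, −78 °C → rt; H2O
Reagents that add atoms: N,N-dimethylformamide, CN(C)C=O
Why: Directed ortho-metalation: the MOM ether guides n-BuLi to its only free ortho position, C3 (C1 carries ring C), far more strongly than the isopropoxy or methoxy groups direct elsewhere, and DMF formylates the aryllithium through a hemiaminal alkoxide that collapses to the aldehyde on aqueous work-up.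

**Step 10**
Reactants: 21 4-(3,4-dimethoxyphenyl)-5-methoxy-3-(methoxymethoxy)-6-(propan-2-yloxy)naphthalene-2-carbaldehyde
Product: 23 vitrofolal B, via bis(dichloroboryl) ester 22 (not isolated)
Conditions: BCl3 (1 M in CH2Cl2, 5 equiv), CH2Cl2, −78 → 0 °C; then H2O
Reagents that add atoms: none
Why: Lewis-acid ether cleavage: BCl3 removes the acetal-type MOM ether and the secondary isopropyl ether at low temperature, whereas the three aryl methyl ethers, none of them ortho to the carbonyl group, should be retained, and hydrolysis of the boron aryloxides frees both phenols.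

**Compound list**
1 | 3-(4-hydroxy-3-methoxyphenyl)propanoic acid (dihydroferulic acid) | COc1cc(CCC(=O)O)ccc1O | starting material
2 | propan-2-yl 3-[3-methoxy-4-(propan-2-yloxy)phenyl]propanoate | COc1cc(CCC(=O)OC(C)C)ccc1OC(C)C | intermediate
3 | 3-[3-methoxy-4-(propan-2-yloxy)phenyl]propanoic acid | COc1cc(CCC(=O)O)ccc1OC(C)C | intermediate
4 | 3-[2-bromo-5-methoxy-4-(propan-2-yloxy)phenyl]propanoic acid | COc1cc(CCC(=O)O)c(Br)cc1OC(C)C | intermediate
5 | 3-[2-bromo-5-methoxy-4-(propan-2-yloxy)phenyl]propanoyl chloride | COc1cc(CCC(=O)Cl)c(Br)cc1OC(C)C | intermediate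
6 | 4-bromo-7-methoxy-6-(propan-2-yloxy)-2,3-dihydro-1H-inden-1-one | O=C1CCc2c(Br)cc(OC(C)C)c(OC)c21 | intermediate
7 | 7-methoxy-6-(propan-2-yloxy)-2,3-dihydro-1H-inden-1-one | O=C1CCc2ccc(OC(C)C)c(OC)c21 | intermediate
8 | 4-bromo-1,2-dimethoxybenzene | COc1ccc(Br)cc1OC | starting material
9 | (3,4-dimethoxyphenyl)magnesium bromide | COc1ccc([Mg]Br)cc1OC | intermediate
10 | 1-(3,4-dimethoxyphenyl)-7-methoxy-6-(propan-2-yloxy)-2,3-dihydro-1H-inden-1-ol (racemic) | COc1ccc(C2(O)CCc3ccc(OC(C)C)c(OC)c32)cc1OC | intermediate
11 | 3-(3,4-dimethoxyphenyl)-4-methoxy-5-(propan-2-yloxy)-1H-indene | COc1ccc(C2=CCc3ccc(OC(C)C)c(OC)c32)cc1OC | intermediate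
12 | bromoform (tribromomethane) | BrC(Br)Br | starting material
13 | 1,1-dibromo-1a-(3,4-dimethoxyphenyl)-2-methoxy-3-(propan-2-yloxy)-1,1a,6,6a-tetrahydrocyclopropa[a]indene (CBr2 bridging former C2 and C3 of 11; racemic, cis-fused) | COc1ccc(cc1OC)C23C(Br)(Br)C2Cc2ccc(OC(C)C)c(OC)c23 | intermediate
14 | 2-bromo-1-(3,4-dimethoxyphenyl)-8-methoxy-7-(propan-2-yloxy)naphthalene | COc1ccc(-c2c(Br)ccc3ccc(OC(C)C)c(OC)c23)cc1OC | intermediate
15 | [1-(3,4-dimethoxyphenyl)-8-methoxy-7-(propan-2-yloxy)naphthalen-2-yl]lithium | [Li]c1ccc2ccc(OC(C)C)c(OC)c2c1-c1ccc(OC)c(OC)c1 | intermediate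
16 | lithium [1-(3,4-dimethoxyphenyl)-8-methoxy-7-(propan-2-yloxy)naphthalen-2-yl]trimethoxyborate | [Li+].CO[B-](OC)(OC)c1ccc2ccc(OC(C)C)c(OC)c2c1-c1ccc(OC)c(OC)c1 | intermediate
17 | 1-(3,4-dimethoxyphenyl)-8-methoxy-7-(propan-2-yloxy)naphthalen-2-ol | COc1ccc(-c2c(O)ccc3ccc(OC(C)C)c(OC)c23)cc1OC | intermediate
18 | 1-(3,4-dimethoxyphenyl)-8-methoxy-2-(methoxymethoxy)-7-(propan-2-yloxy)naphthalene | COCOc1ccc2ccc(OC(C)C)c(OC)c2c1-c1ccc(OC)c(OC)c1 | intermediate
19 | [4-(3,4-dimethoxyphenyl)-5-methoxy-3-(methoxymethoxy)-6-(propan-2-yloxy)naphthalen-2-yl]lithium | [Li]c1cc2ccc(OC(C)C)c(OC)c2c(-c2ccc(OC)c(OC)c2)c1OCOC | intermediate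
20 | lithium [4-(3,4-dimethoxyphenyl)-5-methoxy-3-(methoxymethoxy)-6-(propan-2-yloxy)naphthalen-2-yl](dimethylamino)methanolate (racemic) | [Li+].[O-]C(N(C)C)c1cc2ccc(OC(C)C)c(OC)c2c(-c2ccc(OC)c(OC)c2)c1OCOC | intermediate
21 | 4-(3,4-dimethoxyphenyl)-5-methoxy-3-(methoxymethoxy)-6-(propan-2-yloxy)naphthalene-2-carbaldehyde | COCOc1c(C=O)cc2ccc(OC(C)C)c(OC)c2c1-c1ccc(OC)c(OC)c1 | intermediate
22 | 3,6-bis[(dichloroboranyl)oxy]-4-(3,4-dimethoxyphenyl)-5-methoxynaphthalene-2-carbaldehyde | COc1ccc(-c2c(OB(Cl)Cl)c(C=O)cc3ccc(OB(Cl)Cl)c(OC)c23)cc1OC | intermediate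
23 | vitrofolal B, 4-(3,4-dimethoxyphenyl)-3,6-dihydroxy-5-methoxynaphthalene-2-carbaldehyde | COc1ccc(-c2c(O)c(C=O)cc3ccc(O)c(OC)c23)cc1OC | target

**Totals**
Total step count: 10. Longest linear sequence: 10 steps (1 → 23); compounds 8 and 12 enter in steps 5 and 6.

**Steps most likely to fail**

Step 6 (carbene ring expansion). tert-Butoxide may deprotonate the indene CH2, so that the carbene is taken up through the indenyl anion at the other C–C bond and bromine ends on the wrong carbon. Addition to the crowded alkene may also be so slow that the carbene is consumed by the alkoxy-arenes or by the product. The fallback sets out from 7 and comes back at 17, replacing steps 5 to 7. Wittig methylenation of 7 (MePPh3Br, KOtBu, THF) would give 7-methoxy-1-methylidene-6-(propan-2-yloxy)-2,3-dihydro-1H-indene F1. Oxidative 1,2-aryl shift with PhI(OH)OTs in aqueous MeOH would expand the ring to 8-methoxy-7-(propan-2-yloxy)-3,4-dihydronaphthalen-2(1H)-one F2. Pd-catalysed α-arylation at the benzylic C1 with 8 (Pd(OAc)2, XPhos, NaOtBu, toluene, 80 °C) would give 1-(3,4-dimethoxyphenyl)-8-methoxy-7-(propan-2-yloxy)-3,4-dihydronaphthalen-2(1H)-one F3. Dehydrogenation with DDQ in dioxane would then deliver naphthol 17, from which steps 8 to 10 follow unchanged.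

Step 3 (Friedel–Crafts closure). The Lewis acid may strip the isopropyl ether during the slow closure at the crowded ortho carbon, or the acylium ion may attack the brominated carbon with bromine migration. The fallback sets out from 4 and comes back at 6. Compound 4 is heated in polyphosphoric acid at 70–80 °C, where ring closure is driven hard and loss of the isopropyl group is accepted, to give 4-bromo-6-hydroxy-7-methoxy-2,3-dihydro-1H-inden-1-one F4. The free phenol is then re-alkylated (2-bromopropane, K2CO3, DMF) to reach 6.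

Step 10 (global deprotection). The chloromethyl methyl ether released next to BCl3 may chloromethylate the electron-rich rings, and prolonged exposure may also cleave the twisted, doubly flanked methoxy group on ring A. The fallback sets out from 21 and comes back at 23. The acetal is exchanged first with HCl in MeOH at 40 °C, which carries the formaldehyde unit away as dimethoxymethane and gives 4-(3,4-dimethoxyphenyl)-3-hydroxy-5-methoxy-6-(propan-2-yloxy)naphthalene-2-carbaldehyde F5. Only the isopropyl ether is then cleaved with BCl3 (2 equiv) in CH2Cl2 at −78 °C, with no chloromethyl ether present, to reach 23.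

**Further compounds**
F1 | step 6 | 7-methoxy-1-methylidene-6-(propan-2-yloxy)-2,3-dihydro-1H-indene | C=C1CCc2ccc(OC(C)C)c(OC)c21
F2 | step 6 | 8-methoxy-7-(propan-2-yloxy)-3,4-dihydronaphthalen-2(1H)-one | O=C1CCc2ccc(OC(C)C)c(OC)c2C1
F3 | step 6 | 1-(3,4-dimethoxyphenyl)-8-methoxy-7-(propan-2-yloxy)-3,4-dihydronaphthalen-2(1H)-one (racemic) | O=C1CCc2ccc(OC(C)C)c(OC)c2C1c1ccc(OC)c(OC)c1
F4 | step 3 | 4-bromo-6-hydroxy-7-methoxy-2,3-dihydro-1H-inden-1-one | O=C1CCc2c(Br)cc(O)c(OC)c21
F5 | step 10 | 4-(3,4-dimethoxyphenyl)-3-hydroxy-5-methoxy-6-(propan-2-yloxy)naphthalene-2-carbaldehyde | COc1ccc(-c2c(O)c(C=O)cc3ccc(OC(C)C)c(OC)c23)cc1OC
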